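The isoflavan is disconnected at O1–C2. The key step exploits that C2 is an unsubstituted methylene on O1 while its neighbour C3 carries the electron-rich ring B. In a 2,3-diarylpropene whose C3=C2 bond is a 1,1-disubstituted alkene and whose ring A has a free ortho phenol, the nucleophile, the acceptor carbon and the radical-stabilising aryl group are already in register. One photoredox operation oxidises this alkene, closes the pyran ring by anti-Markovnikov O1–C2 bond formation and sets C3 by hydrogen-atom transfer from a chiral thiol. The precursor comes from Negishi coupling of a ring A benzylzinc reagent with a ring B alkenyl triflate, whose 1,1-dimethylallyl group is installed by aromatic Claisen rearrangement.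

Key step: step 13

Assumption: the sense of induction of the thiol cannot be predicted. The antipode that leads to (3S) is meant, and the first experiment shows which one that is. Both antipodes are accessible from BINOL by mono-O-methylation, O-thiocarbamoylation, Newman–Kwart rearrangement and reductive cleavage. This catalyst preparation is not counted in the steps.

Design notes:
- **Configuration.** At C3 the ranking is C2 > C1' > C4 > H, and the target SMILES reads S.
- **O7 as pivalate rather than ether.** Ring A becomes harder to oxidise, so the hole should sit on the ring B styrene and not on the phenol. The cyclised product becomes less prone to re-oxidation, and the ring A benzyl chloride is stabilised.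
- **O3' and O4' as MOM ethers.** Ring B stays the most electron-rich part, and the catechol is freed last, under acid and never under base.
- **Late unmasking of the phenol.** It is freed only after the alkene is in place. The precursor is kept away from strong acid, which would close it in the Markovnikov sense.

Step 1
Reactants: 1 2,3,4-trihydroxyacetophenone; 2 1-bromo-3-methylbut-2-ene
Product: 3 1-[2,3-dihydroxy-4-(3-methylbut-2-enyloxy)phenyl]ethanone
Conditions: 2 (1.0 equiv), NaHCO3, DMF, 40 °C
Reagents that add atoms: none
Why: Williamson etherification that is regioselective because NaHCO3 ionises only the most acidic 4-OH (para to the acetyl group), the 2-OH being tied up in a hydrogen bond to the carbonyl and the 3-OH lacking conjugation with it.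

Step 2
Reactants: 3 1-[2,3-dihydroxy-4-(3-methylbut-2-enyloxy)phenyl]ethanone
Product: 4 1-[2-hydroxy-3-(methoxymethoxy)-4-(3-methylbut-2-enyloxy)phenyl]ethanone
Conditions: MOMCl (1.1 equiv), iPr2NEt, CH2Cl2, 0 °C to rt
Reagents that add atoms: chloromethyl methyl ether (MOMCl), COCCl
Why: MOM ether formation (O-alkylation with a chloromethyl ether) that takes the free 3-OH, since the chelated 2-OH reacts much more slowly with MOMCl and a tertiary amine.

Step 3
Reactants: 4 1-[2-hydroxy-3-(methoxymethoxy)-4-(3-methylbut-2-enyloxy)phenyl]ethanone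
Product: 5 1-[2-methoxy-3-(methoxymethoxy)-4-(3-methylbut-2-enyloxy)phenyl]ethanone
Conditions: MeI, K2CO3, DMF, 40 °C
Reagents that add atoms: iodomethane, CI
Why: Williamson O-methylation of the remaining chelated phenol, for which carbonate in a dipolar aprotic solvent is strong enough while leaving the methyl ketone unenolised.

Step 4
Reactants: 5 1-[2-methoxy-3-(methoxymethoxy)-4-(3-methylbut-2-enyloxy)phenyl]ethanone
Product: 6 1-[4-hydroxy-2-methoxy-3-(methoxymethoxy)-5-(2-methylbut-3-en-2-yl)phenyl]ethanone
Conditions: PhNEt2, 195 °C, sealed tube, Ar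
Reagents that add atoms: none
Why: Aromatic Claisen rearrangement: the [3,3] shift turns the O-prenyl group end for end and delivers it as the 1,1-dimethylallyl group to C5, the only open ortho position because C3 is oxygenated, and the basic solvent speeds rearomatisation and holds back acid-induced follow-up reactions of the new ortho-allyl phenol.

Step 5
Reactants: 6 1-[4-hydroxy-2-methoxy-3-(methoxymethoxy)-5-(2-methylbut-3-en-2-yl)phenyl]ethanone
Product: 7 1-[2-methoxy-3,4-bis(methoxymethoxy)-5-(2-methylbut-3-en-2-yl)phenyl]ethanone
Conditions: MOMCl, iPr2NEt, CH2Cl2, 0 to 40 °C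
Reagents that add atoms: chloromethyl methyl ether (MOMCl), COCCl
Why: MOM ether formation on the new 4-OH, which is hindered but acidic (para to the acetyl group) and is met by a small, very reactive electrophile.

Step 6
Reactants: 7 1-[2-methoxy-3,4-bis(methoxymethoxy)-5-(2-methylbut-3-en-2-yl)phenyl]ethanone
Product: 9 1-[2-methoxy-3,4-bis(methoxymethoxy)-5-(2-methylbut-3-en-2-yl)phenyl]ethenyl trifluoromethanesulfonate, via potassium enolate 8 (not isolated)
Conditions: KN(SiMe3)2, THF, −78 °C; PhNTf2, −78 to 0 °C; Et3N-deactivated silica
Reagents that add atoms: N-phenylbis(trifluoromethanesulfonimide), O=S(=O)(C(F)(F)F)N(c1ccccc1)S(=O)(=O)C(F)(F)F; potassium bis(trimethylsilyl)amide, [K+].C[Si](C)(C)[N-][Si](C)(C)C (potassium stays only in 8)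
Why: Enolate O-sulfonylation (alkenyl triflate synthesis): the acetyl group is the only enolisable site, so deprotonation at low temperature and trapping with PhNTf2 can give only the terminal alkenyl triflate, which already contains C3=C2 of the precursor.

Step 7
Reactants: 10 2,4-dihydroxybenzaldehyde
Product: 11 4-formyl-3-hydroxyphenyl pivalate
Conditions: PivCl (1.05 equiv), Et3N, CH2Cl2, 0 °C
Reagents that add atoms: pivaloyl chloride, CC(C)(C)C(=O)Cl
Why: Selective O-acylation: one equivalent of pivaloyl chloride esterifies the free 4-OH, the 2-OH being deactivated by its hydrogen bond to the aldehyde.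

Step 8
Reactants: 11 4-formyl-3-hydroxyphenyl pivalate
Product: 12 3-(tert-butyldimethylsilyloxy)-4-formylphenyl pivalate
Conditions: TBSCl, imidazole, DMF, rt
Reagents that add atoms: tert-butyldimethylsilyl chloride, CC(C)(C)[Si](C)(C)Cl
Why: Silyl ether formation with TBSCl and imidazole masks the future O1 with a group that is orthogonal to pivalate and MOM and tolerates organozinc chemistry.

Step 9
Reactants: 12 3-(tert-butyldimethylsilyloxy)-4-formylphenyl pivalate
Product: 13 3-(tert-butyldimethylsilyloxy)-4-(hydroxymethyl)phenyl pivalate
Conditions: NaBH4, THF/EtOH, −10 °C; aq NH4Cl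
Reagents that add atoms: none
Why: Borohydride reduction of the aldehyde, run cold and quenched promptly so that the silyl group does not migrate from the phenol oxygen to the new alkoxide, with the hindered aryl pivalate left intact.

Step 10
Reactants: 13 3-(tert-butyldimethylsilyloxy)-4-(hydroxymethyl)phenyl pivalate
Product: 14 3-(tert-butyldimethylsilyloxy)-4-(chloromethyl)phenyl pivalate
Conditions: SOCl2, pyridine, CH2Cl2, 0 °C
Reagents that add atoms: thionyl chloride, O=S(Cl)Cl
Why: Deoxychlorination of a benzylic alcohol with SOCl2 buffered by pyridine, giving a chloride that the para acyloxy group makes far less prone to ionisation and self-condensation than a 2,4-dialkoxybenzyl chloride.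

Step 11
Reactants: 14 3-(tert-butyldimethylsilyloxy)-4-(chloromethyl)phenyl pivalate; 9 1-[2-methoxy-3,4-bis(methoxymethoxy)-5-(2-methylbut-3-en-2-yl)phenyl]ethenyl trifluoromethanesulfonate
Product: 16 3-(tert-butyldimethylsilyloxy)-4-{2-[2-methoxy-3,4-bis(methoxymethoxy)-5-(2-methylbut-3-en-2-yl)phenyl]prop-2-enyl}phenyl pivalate, via benzylzinc chloride 15 (not isolated)
Conditions: Zn dust, LiCl, THF, rt; then 9, Pd(PPh3)4 (5 mol%), THF, rt to 45 °C
Reagents that add atoms: zinc, [Zn] (kept only in 15)
Why: LiCl-promoted zinc insertion into the benzylic chloride followed by Negishi coupling: the mild benzylzinc reagent tolerates ester, silyl ether and acetals, and its coupling with the alkenyl triflate at zerovalent palladium forms C3–C4 and puts the 1,1-disubstituted alkene in place directly under non-basic conditions that do not move it into conjugation.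

Step 12
Reactants: 16 3-(tert-butyldimethylsilyloxy)-4-{2-[2-methoxy-3,4-bis(methoxymethoxy)-5-(2-methylbut-3-en-2-yl)phenyl]prop-2-enyl}phenyl pivalate
Product: 17 3-hydroxy-4-{2-[2-methoxy-3,4-bis(methoxymethoxy)-5-(2-methylbut-3-en-2-yl)phenyl]prop-2-enyl}phenyl pivalate (cyclisation precursor)
Conditions: Bu4NF/AcOH (1:1), THF, 0 °C
Reagents that add atoms: none
Why: Fluoride-induced cleavage of the aryl silyl ether, buffered with acetic acid so that neither the pivalate nor the doubly activated C4 methylene meets a strong base, and free of strong acid that would close the phenol onto the alkene in the Markovnikov sense.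

Step 13
Reactants: 17 3-hydroxy-4-{2-[2-methoxy-3,4-bis(methoxymethoxy)-5-(2-methylbut-3-en-2-yl)phenyl]prop-2-enyl}phenyl pivalate
Product: 18 (3S)-2'-methoxy-3',4'-bis(methoxymethoxy)-5'-(2-methylbut-3-en-2-yl)isoflavan-7-yl pivalate
Conditions: 3,6-di-tert-butyl-9-mesityl-10-phenylacridinium tetrafluoroborate (5 mol%), 2'-methoxy-1,1'-binaphthyl-2-thiol (20 mol%, the enantiomer that gives 18), 2,6-lutidine (20 mol%), ClCH2CH2Cl (0.05 M, degassed), 450 nm LED, −20 °C
Reagents that add atoms: none
Why: Proposed new method: the excited acridinium removes one electron from the most electron-rich π system, the ring B-conjugated C3=C2 alkene; the ring A phenol adds to the unsubstituted terminus C2 (O1–C2 bond), the proton is lost, and the resulting tertiary benzylic C3 radical takes a hydrogen atom from the chiral aryl thiol, whose thiyl radical is reduced by the acridinyl radical and reprotonated, so that the whole event is a redox-neutral isomerisation. The closest known reaction types are the racemic acridinium/thiol anti-Markovnikov hydroetherification of alkenols and enantioselective hydrogen-atom transfer from chiral thiols to prochiral carbon radicals (radical-chain hydrosilylation, photochemical deracemisation and hydroamination); joining the two, and doing so with a phenol nucleophile, is without precedent. The pyran ring closes 6-endo-trig, because attack at C2 leaves the stabilised benzylic radical whereas 5-exo attack at C3 would leave a primary one, and 2,6-lutidine removes adventitious acid that could trigger the ionic Markovnikov 5-exo closure. C3 is the only new stereocentre and is set solely by the axially chiral thiol, which has to tell apart the two faces of a planar radical flanked by the 2'-methoxyaryl group, C2 and C4; an aryl thiol is chosen because its S–H bond is weaker than the benzylic C3–H bond being made, so that transfer should be fast and practically irreversible and the thiyl radical should not racemise the product, and the low temperature should sharpen face selection. Chemoselectivity is needed between three oxidisable sites and is secured by the substrate: the trioxygenated styrene of ring B is oxidised more easily than the pivalate-deactivated ring A phenol and far more easily than the isolated vinyl group, which sits on a quaternary carbon at C5', out of reach of the C3 radical.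

Step 14
Reactants: 18 (3S)-2'-methoxy-3',4'-bis(methoxymethoxy)-5'-(2-methylbut-3-en-2-yl)isoflavan-7-yl pivalate
Product: 20 (3S)-7,3',4'-trihydroxy-2'-methoxy-5'-(1,1-dimethylallyl)isoflavan, via free 7-phenol 19 (not isolated)
Conditions: K2CO3, MeOH, rt to 40 °C, Ar; then conc. HCl to ca. 1 M, MeOH, 40 °C
Reagents that add atoms: none
Why: Base-catalysed transesterification of the aryl pivalate while the catechol is still masked, then acid-catalysed acetal exchange of both MOM ethers with methanol in the same flask; the acid is too weak to protonate the monosubstituted alkene, methanol traps the formaldehyde equivalent as dimethoxymethane, and C3, which bears no acidic or ionisable bond, keeps its configuration.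

Compound list
1 | 2,3,4-trihydroxyacetophenone | CC(=O)c1ccc(O)c(O)c1O | starting material
2 | 1-bromo-3-methylbut-2-ene (prenyl bromide) | CC(C)=CCBr | starting material
3 | 1-[2,3-dihydroxy-4-(3-methylbut-2-enyloxy)phenyl]ethanone | CC(=O)c1ccc(OCC=C(C)C)c(O)c1O | intermediate
4 | 1-[2-hydroxy-3-(methoxymethoxy)-4-(3-methylbut-2-enyloxy)phenyl]ethanone | CC(=O)c1ccc(OCC=C(C)C)c(OCOC)c1O | intermediate
5 | 1-[2-methoxy-3-(methoxymethoxy)-4-(3-methylbut-2-enyloxy)phenyl]ethanone | CC(=O)c1ccc(OCC=C(C)C)c(OCOC)c1OC | intermediate
6 | 1-[4-hydroxy-2-methoxy-3-(methoxymethoxy)-5-(2-methylbut-3-en-2-yl)phenyl]ethanone | CC(=O)c1cc(C(C)(C)C=C)c(O)c(OCOC)c1OC | intermediate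
7 | 1-[2-methoxy-3,4-bis(methoxymethoxy)-5-(2-methylbut-3-en-2-yl)phenyl]ethanone | CC(=O)c1cc(C(C)(C)C=C)c(OCOC)c(OCOC)c1OC | intermediate
8 | potassium enolate of 7 (not isolated) | [K+].C=C([O-])c1cc(C(C)(C)C=C)c(OCOC)c(OCOC)c1OC | intermediate
9 | 1-[2-methoxy-3,4-bis(methoxymethoxy)-5-(2-methylbut-3-en-2-yl)phenyl]ethenyl trifluoromethanesulfonate | C=C(OS(=O)(=O)C(F)(F)F)c1cc(C(C)(C)C=C)c(OCOC)c(OCOC)c1OC | intermediate
10 | 2,4-dihydroxybenzaldehyde | O=Cc1ccc(O)cc1O | starting material
11 | 4-formyl-3-hydroxyphenyl pivalate | CC(C)(C)C(=O)Oc1ccc(C=O)c(O)c1 | intermediate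
12 | 3-(tert-butyldimethylsilyloxy)-4-formylphenyl pivalate | CC(C)(C)C(=O)Oc1ccc(C=O)c(O[Si](C)(C)C(C)(C)C)c1 | intermediate
13 | 3-(tert-butyldimethylsilyloxy)-4-(hydroxymethyl)phenyl pivalate | CC(C)(C)C(=O)Oc1ccc(CO)c(O[Si](C)(C)C(C)(C)C)c1 | intermediate
14 | 3-(tert-butyldimethylsilyloxy)-4-(chloromethyl)phenyl pivalate | CC(C)(C)C(=O)Oc1ccc(CCl)c(O[Si](C)(C)C(C)(C)C)c1 | intermediate
15 | [2-(tert-butyldimethylsilyloxy)-4-(pivaloyloxy)benzyl]zinc chloride (not isolated) | CC(C)(C)C(=O)Oc1ccc(C[Zn]Cl)c(O[Si](C)(C)C(C)(C)C)c1 | intermediate
16 | 3-(tert-butyldimethylsilyloxy)-4-{2-[2-methoxy-3,4-bis(methoxymethoxy)-5-(2-methylbut-3-en-2-yl)phenyl]prop-2-enyl}phenyl pivalate | C=CC(C)(C)c1cc(C(=C)Cc2ccc(OC(=O)C(C)(C)C)cc2O[Si](C)(C)C(C)(C)C)c(OC)c(OCOC)c1OCOC | intermediate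
17 | 3-hydroxy-4-{2-[2-methoxy-3,4-bis(methoxymethoxy)-5-(2-methylbut-3-en-2-yl)phenyl]prop-2-enyl}phenyl pivalate (precursor of the key step) | C=CC(C)(C)c1cc(C(=C)Cc2ccc(OC(=O)C(C)(C)C)cc2O)c(OC)c(OCOC)c1OCOC | intermediate
18 | (3S)-2'-methoxy-3',4'-bis(methoxymethoxy)-5'-(2-methylbut-3-en-2-yl)isoflavan-7-yl pivalate (product of the key step) | C=CC(C)(C)c1cc([C@H]2COc3cc(OC(=O)C(C)(C)C)ccc3C2)c(OC)c(OCOC)c1OCOC | intermediate
19 | (3S)-7-hydroxy-2'-methoxy-3',4'-bis(methoxymethoxy)-5'-(2-methylbut-3-en-2-yl)isoflavan (not isolated) | C=CC(C)(C)c1cc([C@H]2COc3cc(O)ccc3C2)c(OC)c(OCOC)c1OCOC | intermediate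
20 | (3S)-7,3',4'-trihydroxy-2'-methoxy-5'-(1,1-dimethylallyl)isoflavan = 4-[(3S)-7-hydroxychroman-3-yl]-3-methoxy-6-(2-methylbut-3-en-2-yl)benzene-1,2-diol | C=CC(C)(C)c1cc([C@H]2COc3cc(O)ccc3C2)c(OC)c(O)c1O | target

Total step count: 14. Longest linear sequence: 10 (steps 1–6, then 11–14); the ring A branch (steps 7–10) joins at step 11.

Steps most likely to fail

1. **Step 13.**
   - What may go wrong:
     - weak face discrimination in the hydrogen-atom transfer;
     - unproductive oxidation of the phenol;
     - thiyl-mediated hydrogen abstraction at C4 that moves the alkene into conjugation;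
     - thiol–ene consumption of the catalyst at the vinyl group.
   - Fallback with known chemistry, setting out from 16 and coming back at 18:
     - Copper-catalysed enantioselective protoboration of the 1,1-disubstituted aryl alkene (CuCl, NaOtBu, a chiral N-heterocyclic carbene or bisphosphine ligand, B2pin2, MeOH, THF) places boron on C2 and hydrogen on C3. The ligand fixes the face of the syn borylcupration, and the reaction should give the primary pinacol boronate F1.
     - The borylcopper species should prefer the aryl-conjugated alkene over the unactivated, neopentyl-type vinyl group.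
     - Oxidation with NaBO3·4H2O in THF/water should give the primary alcohol F2; the hindered pivalate is expected to survive the short, mildly basic treatment.
     - Buffered Bu4NF/AcOH frees O1 to give the hydroxy phenol F3.
     - A Mitsunobu etherification (PPh3, DIAD, THF) closes O1–C2 at the primary carbon without touching C3 and returns 18.

2. **Step 4.**
   - What may go wrong:
     - thermal loss of the prenyl group from the acyl-activated aryl ether;
     - on prolonged heating, onward isomerisation of the allyl group (abnormal Claisen pathway);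
     - ring closure of the new phenol onto the alkene.
   - Fallback without any sigmatropic step, setting out from 1 and coming back at 7:
     - Twofold MOM protection (MOMCl, iPr2NEt), which spares the chelated 2-OH, gives 1-[2-hydroxy-3,4-bis(methoxymethoxy)phenyl]ethanone F4.
     - MeI/K2CO3 gives 1-[2-methoxy-3,4-bis(methoxymethoxy)phenyl]ethanone F5.
     - NBS in MeCN at 0 °C brominates C5 (para to the 2-methoxy group, ortho to O4, meta to the acetyl group) to give 1-[5-bromo-2-methoxy-3,4-bis(methoxymethoxy)phenyl]ethanone F6.
     - A ligand-controlled γ-selective Suzuki–Miyaura coupling with 3-methylbut-2-enylboronic acid pinacol ester delivers the branched 1,1-dimethylallyl group and returns 7. Conditions: Pd(OAc)2, a bulky dialkylbiarylphosphine chosen for branched selectivity, K3PO4, THF/water.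

3. **Step 11.**
   - What may go wrong:
     - Wurtz-type homocoupling during zinc insertion;
     - slow transmetalation, which leaves the electron-rich alkenyl triflate time to decay.
   - Fallback by reversal of polarity, setting out from 9 and 14 and coming back at 16:
     - Miyaura borylation of 9 (B2pin2, PdCl2(PPh3)2, PPh3, KOPh, toluene, 50 °C) gives the alkenyl pinacol boronate F7.
     - F7 is joined to benzyl chloride 14, now the electrophile, by Suzuki–Miyaura coupling (Pd(OAc)2, SPhos, K3PO4, toluene, 60 °C) to return 16.

Further compounds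
F1 | step 13 | primary pinacol boronate: 3-(tert-butyldimethylsilyloxy)-4-{(2S)-2-[2-methoxy-3,4-bis(methoxymethoxy)-5-(2-methylbut-3-en-2-yl)phenyl]-3-(4,4,5,5-tetramethyl-1,3,2-dioxaborolan-2-yl)propyl}phenyl pivalate | C=CC(C)(C)c1cc([C@@H](CB2OC(C)(C)C(C)(C)O2)Cc3ccc(OC(=O)C(C)(C)C)cc3O[Si](C)(C)C(C)(C)C)c(OC)c(OCOC)c1OCOC
F2 | step 13 | primary alcohol: 3-(tert-butyldimethylsilyloxy)-4-{(2S)-3-hydroxy-2-[2-methoxy-3,4-bis(methoxymethoxy)-5-(2-methylbut-3-en-2-yl)phenyl]propyl}phenyl pivalate | C=CC(C)(C)c1cc([C@@H](CO)Cc2ccc(OC(=O)C(C)(C)C)cc2O[Si](C)(C)C(C)(C)C)c(OC)c(OCOC)c1OCOC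
F3 | step 13 | hydroxy phenol: 3-hydroxy-4-{(2S)-3-hydroxy-2-[2-methoxy-3,4-bis(methoxymethoxy)-5-(2-methylbut-3-en-2-yl)phenyl]propyl}phenyl pivalate | C=CC(C)(C)c1cc([C@@H](CO)Cc2ccc(OC(=O)C(C)(C)C)cc2O)c(OC)c(OCOC)c1OCOC
F4 | step 4 | 1-[2-hydroxy-3,4-bis(methoxymethoxy)phenyl]ethanone | CC(=O)c1ccc(OCOC)c(OCOC)c1O
F5 | step 4 | 1-[2-methoxy-3,4-bis(methoxymethoxy)phenyl]ethanone | CC(=O)c1ccc(OCOC)c(OCOC)c1OC
F6 | step 4 | 1-[5-bromo-2-methoxy-3,4-bis(methoxymethoxy)phenyl]ethanone | CC(=O)c1cc(Br)c(OCOC)c(OCOC)c1OC
F7 | step 11 | alkenyl pinacol boronate: 2-{1-[2-methoxy-3,4-bis(methoxymethoxy)-5-(2-methylbut-3-en-2-yl)phenyl]ethenyl}-4,4,5,5-tetramethyl-1,3,2-dioxaborolane | C=C(B1OC(C)(C)C(C)(C)O1)c1cc(C(C)(C)C=C)c(OCOC)c(OCOC)c1OC
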